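## Structural features

The target is a diaryl ketone in which a benzene ring A (C1–C6) and a pyrrole ring B (N1', C2'–C5') are joined through one carbonyl carbon that links C1 of ring A to C2' of ring B. Ring A carries four contiguous substituents: the acyl group at C1, hydroxyls at C2 and C4, and between them at C3 a saturated 4-methylpentyl chain (C1''–C5'', methyl branch on C4''). Ring B carries chlorine at C4' and C5' and a free N–H. There is no stereocentre and no stereogenic alkene, so no neighbouring stereocentres have to be related. The fragile parts are the two C–Cl bonds on the pyrrole (hydrogenolysis over palladium, photolysis), the acidic N1'–H, and the free phenols, of which the C2 hydroxyl is tied to the ketone oxygen in a six-membered hydrogen-bonded chelate and is far less reactive than the C4 hydroxyl. The real difficulty is regiochemical: C3 is the most crowded carbon of ring A, and intermolecular alkylation of a resorcinol nucleus goes mainly to oxygen or to the open C5 position. The key step exploits the O4–C4=C3 enol-ether unit of ring A: an allyl group parked on O4 is handed over intramolecularly to C3, and the O2–H···O=C chelate, by fixing the C1=C2 and C3=C4 double bonds, steers that transfer to C3 and away from C5. The allylic transposition built into the shift converts a branched 1-isopropylallyl group on oxygen into the linear C1''–C5'' chain on carbon, leaving only the C2''=C3'' alkene to be removed.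

## Logic of the disconnections

9 ⇒ 8. No skeletal bond is cut. Two C–H bonds (at C2'' and C3'') are removed in the retrosynthetic sense to reveal a C2''=C3'' alkene, the footprint of a [3,3] shift. This costs one step and makes the chain a Claisen retron. The forward step must saturate a disubstituted alkene without touching the two C–Cl bonds, the ketone or ring B.

8 ⇒ 6 (through 7). The C3–C1'' bond is cut and the O4–C3'' bond is reconnected. The cut is made here because C3 cannot be alkylated selectively from outside, whereas delivery from the neighbouring oxygen is intramolecular and site-specific. The gain is that a C–C bond at the most hindered ring carbon becomes an O–C bond at the most accessible phenol. The forward step must prefer C3 over C5, which calls for a free, chelated C2 hydroxyl in 6, and the rest of the molecule must survive heating.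

6 ⇒ 4 + 5. The O4–C3'' ether bond is cut. This separates the whole six-carbon chain as a commercial secondary allylic alcohol from a fully assembled dihydroxy ketone. The forward etherification must occur at the carbinol carbon without allylic transposition, and at O4 in preference to O2 and N1'.

4 ⇒ 1 + 2 (through 3). The bond between C1 of ring A and the carbonyl carbon is cut. Both halves are commercial, and both chlorine atoms arrive already in place, so no halogenation is needed anywhere. The forward acylation must take place on carbon, para to one hydroxyl and ortho to the other, and the pyrrole acid must not decarboxylate first.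

## Other disconnections considered

Alternative 1: The cut is through ring B at N1'–C5' and C2'–C3'. In the forward direction the aminoketone A1 (2-amino-1-[2,4-dimethoxy-3-(4-methylpentyl)phenyl]ethan-1-one) would be condensed with the chlorovinamidinium salt A2 (2-chloro-1,3-bis(dimethylamino)trimethinium hexafluorophosphate) to give the 4'-chloropyrrolyl ketone A3.
- In its favour: the pyrrole is built regiospecifically with the C4' chlorine in place, under ionic conditions at moderate temperature. The chain would be put on ring A early by directed lithiation between two methoxy groups, so the C3/C5 question never arises. On ring A regiocontrol and on mildness of the key step this plan is the better one.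
- Against it: A3 still lacks the C5' chlorine. A late electrophilic chlorination would have to discriminate between C5' of ring B and the activated C5 of the dimethoxy ring A. Two methyl ethers must then be cleaved, and A1 is a self-condensing α-aminoketone that needs several steps to make.
- Comparison: the chosen plan takes both chlorines from one commercial acid, needs no protecting groups and is about half as long. Alternative 1 exchanges a hot pericyclic step for a longer sequence with a chemoselectivity problem at the end.

Alternative 2: The cut is through ring A at C1–C2 and C5–C6. In the forward direction the diene A4 (1-methoxy-2-(4-methylpentyl)-1,3-bis(trimethylsilyloxy)buta-1,3-diene) would add to the terminal ynone A5 (tert-butyl 2,3-dichloro-5-(prop-2-ynoyl)-1H-pyrrole-1-carboxylate). Loss of methanol and of the silyl groups would give the N-Boc ketone A6, and Boc removal would give the target.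
- In its favour: all four substituents of ring A arrive in one convergent step, with regiochemistry set by polarity matching (the CH2 terminus of A4 to the β-carbon of A5). The phenols emerge unprotected and no alkene has to be hydrogenated next to C–Cl bonds. On regiochemical certainty this plan equals the chosen one, and it is better in avoiding the reduction.
- Against it: A4 is a moisture-sensitive, fully substituted ketene acetal whose internal alkyl group disfavours the reactive s-cis conformation. A5 needs N-protection and an ynone synthesis from the acid, and it can react in a stepwise Michael sense to give open-chain or pyranone products. A deprotection follows.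
- Comparison: the chosen plan is linear but shorter and uses only stable, commercial components. Alternative 2 is more convergent and builds more complexity in its key step, at the price of two sensitive partners and more steps overall.

Alternative 3: The cut converts the ketone oxygen and the N1'–C2' bond back into a pyridine N-oxide. In the forward direction irradiation of A7 (2,3-dichloro-6-[2,4-dimethoxy-3-(4-methylpentyl)phenyl]pyridine 1-oxide) would move oxygen to the aryl-bearing carbon and contract the ring to the aroylpyrrole A8.
- In its favour: A7 is a simple biaryl, accessible by Suzuki coupling with Pd(PPh3)4 from a commercial trihalopyridine, so both chlorines again come ready-made. On that point it is the equal of the chosen plan. The diaryl ketone is created without any acylation chemistry.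
- Against it: this photoisomerisation passes through oxaziridine and oxazepine intermediates and branches easily to deoxygenation and hydroxypyridines. In A7 the oxygen can migrate to either α-carbon, and only migration to the aryl-bearing one leads to A8. The C–Cl bonds are themselves photolabile. N-oxidation of so electron-poor a pyridine needs forcing peracid conditions, and two methyl ethers remain to be cleaved.
- Comparison: the chosen plan relies on a thermal, concerted step whose regiochemistry is set by a ground-state chelate. Alternative 3 relies on an excited-state cascade with several exits, and it is longer.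

Key step: step 3

Remark on the chemistry (assumption): alcohol 5 is used as the racemate, because its carbinol stereocentre is erased in step 3; compounds 6 and 7 are therefore racemic. The C2 hydroxyl and N1'–H are deliberately left unprotected in 6: the first is needed for the chelate that directs the rearrangement, and protecting the second would add two steps.

## Route

Step 1
Reactants: 1 resorcinol; 2 4,5-dichloro-1H-pyrrole-2-carboxylic acid
Product: 4 (4,5-dichloro-1H-pyrrol-2-yl)(2,4-dihydroxyphenyl)methanone, via difluoroboron chelate 3 (not isolated)
Conditions: BF3·OEt2 (neat, excess), 85 °C, Ar; then aq. NaOAc, 60 °C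
Reagents that add atoms: none
Why: BF3-mediated Friedel–Crafts acylation of resorcinol with a free carboxylic acid should go para to one hydroxyl and ortho to the other, the ketone then deactivating the ring against a second acylation; the O,O-difluoroboron chelate 3 of the ortho-hydroxy ketone is hydrolysed in the buffered aqueous work-up, and the two chlorines make the pyrrole acid less prone to protodecarboxylation.

Step 2
Reactants: 4 (4,5-dichloro-1H-pyrrol-2-yl)(2,4-dihydroxyphenyl)methanone; 5 rac-4-methylpent-1-en-3-ol
Product: 6 rac-(4,5-dichloro-1H-pyrrol-2-yl){2-hydroxy-4-[(4-methylpent-1-en-3-yl)oxy]phenyl}methanone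
Conditions: PPh3, DIAD, THF, 0 °C → rt (one equivalent of 5)
Reagents that add atoms: none
Why: Mitsunobu etherification: the C4 hydroxyl, para to the ketone, is the most acidic and least hindered pronucleophile, while the chelated C2 hydroxyl and the less acidic N1'–H should stay behind; direct displacement at the activated carbinol carbon gives the branched ether, and the inversion is of no consequence with racemic 5.

Step 3
Reactants: 6 rac-(4,5-dichloro-1H-pyrrol-2-yl){2-hydroxy-4-[(4-methylpent-1-en-3-yl)oxy]phenyl}methanone
Product: 8 (E)-(4,5-dichloro-1H-pyrrol-2-yl)[2,4-dihydroxy-3-(4-methylpent-2-en-1-yl)phenyl]methanone, via cyclohexadienone 7 (not isolated)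
Conditions: PhNEt2 (degassed), 190 °C, Ar, sealed tube
Reagents that add atoms: none
Why: Heating should induce a concerted, suprafacial [3,3]-sigmatropic shift (aromatic Claisen rearrangement) in which the terminal CH2 (C1'') bonds to C3 of ring A while the O4–C3'' bond breaks through a six-membered chair-like transition state. The first-formed cyclohexadienone 7 should tautomerise at once to the phenol 8, which makes the process irreversible. The closest known reaction type is the thermal rearrangement of 4-allyloxy-2-hydroxyaryl ketones to 3-allyl-2,4-dihydroxyaryl ketones. No ring is closed; the six-membered array exists only in the transition state. No stereocentre persists, since the carbinol carbon of 6 becomes sp2 and the sp3 ring carbon of 7 is lost on enolisation; a pseudo-equatorial isopropyl group in the chair should favour the E alkene, and any Z isomer converges on the same product in step 4. The selectivity needed is C3 over C5: the O2–H···O=C chelate fixes the C1=C2 and C3=C4 double bonds, so O4–C4=C3 is the better enol-ether component, and the bond-forming terminus is an unsubstituted CH2 that fits between the two oxygens. The basic amine solvent should suppress acid-promoted ionisation of the secondary allylic ether and cyclisation of the new phenol onto the alkene. The C–Cl bonds, the N–H and the diaryl ketone are expected to be inert under these neutral thermal conditions.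

Step 4
Reactants: 8 (E)-(4,5-dichloro-1H-pyrrol-2-yl)[2,4-dihydroxy-3-(4-methylpent-2-en-1-yl)phenyl]methanone
Product: 9 (4,5-dichloro-1H-pyrrol-2-yl)[2,4-dihydroxy-3-(4-methylpentyl)phenyl]methanone
Conditions: H2 (3 atm), RhCl(PPh3)3 (cat.), toluene/EtOH, 40 °C
Reagents that add atoms: none
Why: Homogeneous hydrogenation with RhCl(PPh3)3 reduces unhindered disubstituted alkenes and should leave the diaryl ketone, ring B and both heteroaryl C–Cl bonds intact, since monovalent rhodium does not insert into such bonds under these conditions, whereas Pd/C would risk hydrodechlorination.

## Compound list

1 | resorcinol (benzene-1,3-diol) | Oc1cccc(O)c1 | starting material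
2 | 4,5-dichloro-1H-pyrrole-2-carboxylic acid | OC(=O)c1cc(Cl)c(Cl)[nH]1 | starting material
3 | O,O-difluoroboron chelate of ketone 4 (2,2-difluoro-1,3,2-benzodioxaborinine ring formed from the C2 phenoxide oxygen and the ketone oxygen; 7-hydroxy, 4-(4,5-dichloro-1H-pyrrol-2-yl)) | Oc1ccc2c(c1)O[B-](F)(F)[O+]=C2c1cc(Cl)c(Cl)[nH]1 | intermediate
4 | (4,5-dichloro-1H-pyrrol-2-yl)(2,4-dihydroxyphenyl)methanone | O=C(c1ccc(O)cc1O)c1cc(Cl)c(Cl)[nH]1 | intermediate
5 | rac-4-methylpent-1-en-3-ol | C=CC(O)C(C)C | starting material
6 | rac-(4,5-dichloro-1H-pyrrol-2-yl){2-hydroxy-4-[(4-methylpent-1-en-3-yl)oxy]phenyl}methanone | C=CC(C(C)C)Oc1ccc(C(=O)c2cc(Cl)c(Cl)[nH]2)c(O)c1 | intermediate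
7 | rac-4-(4,5-dichloro-1H-pyrrole-2-carbonyl)-3-hydroxy-2-[(E)-4-methylpent-2-en-1-yl]cyclohexa-3,5-dien-1-one | CC(C)/C=C/CC1C(=O)C=CC(C(=O)c2cc(Cl)c(Cl)[nH]2)=C1O | intermediate
8 | (E)-(4,5-dichloro-1H-pyrrol-2-yl)[2,4-dihydroxy-3-(4-methylpent-2-en-1-yl)phenyl]methanone | CC(C)/C=C/Cc1c(O)ccc(C(=O)c2cc(Cl)c(Cl)[nH]2)c1O | intermediate
9 | (4,5-dichloro-1H-pyrrol-2-yl)[2,4-dihydroxy-3-(4-methylpentyl)phenyl]methanone | CC(C)CCCc1c(O)ccc(C(=O)c2cc(Cl)c(Cl)[nH]2)c1O | target

## Step count and least certain steps

Total step count: 4. Longest linear sequence: 4 steps (1 → 4 → 6 → 8 → 9).

Step 3 (key step). What may go wrong: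
- migration of the allyl unit to C5 if the chelate loosens at high temperature;
- heterolysis of the secondary allylic C–O bond, since the para-acyl phenoxide is a good leaving group, leading to loss or scrambling of the side chain;
- ring closure of the liberated C4 hydroxyl onto the new alkene.

Fallback (a change from sigmatropic delivery to directed lithiation): setting out from 1, O-methylation with Me2SO4 and K2CO3 in acetone would give 1,3-dimethoxybenzene F1. Lithiation with n-BuLi in THF at 0 °C occurs between the two methoxy groups, and alkylation with 1-bromo-4-methylpentane would give 1,3-dimethoxy-2-(4-methylpentyl)benzene F2. Cleavage of both ethers with BBr3 in CH2Cl2 would give 2-(4-methylpentyl)benzene-1,3-diol F3. Acylation of F3 with 2 in BF3·OEt2, as in step 1, can only occur at the position ortho to one and para to the other hydroxyl, and would return to the route at 9.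

Step 2. What may go wrong:
- allylic transposition during the displacement, so that oxygen attacks the terminal CH2 and gives the linear ether;
- slow activation of the hindered, α-branched alcohol, with elimination or hydrazide alkylation taking over;
- competing alkylation at N1'.

Fallback (a change from phosphonium activation to metal-allyl chemistry): setting out from 5, methyl chloroformate and pyridine would give rac-methyl 4-methylpent-1-en-3-yl carbonate F4. The lithium 4-phenoxide of 4, made with one equivalent of LiOt-Bu so that only the most acidic hydroxyl is ionised, would then be allylated with F4 in THF at 50 °C using [Ir(cod)Cl]2 and a phosphoramidite ligand. The allyliridium intermediate is attacked at its substituted terminus, so the branched ether is expected, and the sequence returns to the route at 6.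

Step 1. What may go wrong:
- protodecarboxylation of the pyrrole acid in the hot acidic medium before it acylates;
- incomplete C-acylation, because the acylating species derived from a pyrrole-conjugated acid is a weak electrophile;
- some second acylation of the very reactive ring.

Fallback (a change to a preformed acid chloride and a protected ring A): setting out from 2, (COCl)2 with catalytic DMF in CH2Cl2 would give 4,5-dichloro-1H-pyrrole-2-carbonyl chloride F5. Friedel–Crafts acylation of 1,3-dimethoxybenzene F1 with F5 and AlCl3 in CH2Cl2 at 0 °C would give (4,5-dichloro-1H-pyrrol-2-yl)(2,4-dimethoxyphenyl)methanone F6. BBr3 in CH2Cl2 would cleave both methyl ethers (including any already lost ortho to the ketone) and return to the route at 4.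

Step 4. What may go wrong:
- slow uptake of hydrogen by the internal, isopropyl-flanked alkene;
- metal-mediated migration of the double bond along the chain;
- catalyst inhibition by the chelating ortho-hydroxy ketone.

Fallback (a change from metal catalysis to metal-free hydrogen transfer): setting out from 8, diimide generated in the flask from 2-nitrobenzenesulfonyl hydrazide and Et3N in CH2Cl2 at room temperature would add hydrogen to the alkene in a concerted syn fashion. Diimide cannot cleave C–Cl bonds or reduce the ketone, and the reaction returns to the route at 9 with no new compound on the way.

## Further compounds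

F1 | step 3 | 1,3-dimethoxybenzene | COc1cccc(OC)c1
F2 | step 3 | 1,3-dimethoxy-2-(4-methylpentyl)benzene | CC(C)CCCc1c(OC)cccc1OC
F3 | step 3 | 2-(4-methylpentyl)benzene-1,3-diol | CC(C)CCCc1c(O)cccc1O
F4 | step 2 | rac-methyl 4-methylpent-1-en-3-yl carbonate | C=CC(OC(=O)OC)C(C)C
F5 | step 1 | 4,5-dichloro-1H-pyrrole-2-carbonyl chloride | O=C(Cl)c1cc(Cl)c(Cl)[nH]1
F6 | step 1 | (4,5-dichloro-1H-pyrrol-2-yl)(2,4-dimethoxyphenyl)methanone | COc1ccc(C(=O)c2cc(Cl)c(Cl)[nH]2)c(OC)c1
F0 | step 4 | none | none
A1 | alternative 1 | 2-amino-1-[2,4-dimethoxy-3-(4-methylpentyl)phenyl]ethan-1-one | CC(C)CCCc1c(OC)ccc(C(=O)CN)c1OC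
A2 | alternative 1 | 2-chloro-1,3-bis(dimethylamino)trimethinium hexafluorophosphate | CN(C)C=C(Cl)C=[N+](C)C.F[P-](F)(F)(F)(F)F
A3 | alternative 1 | (4-chloro-1H-pyrrol-2-yl)[2,4-dimethoxy-3-(4-methylpentyl)phenyl]methanone | CC(C)CCCc1c(OC)ccc(C(=O)c2cc(Cl)c[nH]2)c1OC
A4 | alternative 2 | 1-methoxy-2-(4-methylpentyl)-1,3-bis(trimethylsilyloxy)buta-1,3-diene | C=C(O[Si](C)(C)C)C(CCCC(C)C)=C(OC)O[Si](C)(C)C
A5 | alternative 2 | tert-butyl 2,3-dichloro-5-(prop-2-ynoyl)-1H-pyrrole-1-carboxylate | C#CC(=O)c1cc(Cl)c(Cl)n1C(=O)OC(C)(C)C
A6 | alternative 2 | tert-butyl 2,3-dichloro-5-[2,4-dihydroxy-3-(4-methylpentyl)benzoyl]-1H-pyrrole-1-carboxylate | CC(C)CCCc1c(O)ccc(C(=O)c2cc(Cl)c(Cl)n2C(=O)OC(C)(C)C)c1O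
A7 | alternative 3 | 2,3-dichloro-6-[2,4-dimethoxy-3-(4-methylpentyl)phenyl]pyridine 1-oxide | CC(C)CCCc1c(OC)ccc(-c2ccc(Cl)c(Cl)[n+]2[O-])c1OC
A8 | alternative 3 | (4,5-dichloro-1H-pyrrol-2-yl)[2,4-dimethoxy-3-(4-methylpentyl)phenyl]methanone | CC(C)CCCc1c(OC)ccc(C(=O)c2cc(Cl)c(Cl)[nH]2)c1OC
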